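A small charge of Z stands in the flask: 1.05 M, less than the 1.5 M of L. These are the earlier runs and the question.

| flask | L | Z | remark | time |
|---|---|---|---|---|
| green | 1.5 M | 0.53 M | run made earlier |  |
| violet | 1.5 M | 2.1 M | run made earlier |  |
| blue | 2.2 M | 1.05 M | run made earlier |  |
| flask | 1.5 M | 1.05 M |  | 4.0 h |

| run | time / h | Q / % | L / % |
|---|---|---|---|
| green | 0.133 | 0.5 | 98.2 |
| green | 0.333 | 0 | 97.2 |
| green | 0.667 | 1.8 | 94.9 |
| green | 1.00 | 1.0 | 93.6 |
| green | 1.33 | 2.6 | 92.9 |
| green | 2.00 | 5.4 | 89.6 |
| green | 2.50 | 4.4 | 89.4 |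
| violet | 0.200 | 0 | 94.2 |
| violet | 0.333 | 3.1 | 90.2 |
| violet | 0.417 | 0 | 90.2 |
| violet | 0.667 | 3.8 | 85.9 |
| violet | 1.00 | 3.7 | 81.6 |
| violet | 1.50 | 8.6 | 77.4 |
| violet | 2.50 | 12.8 | 73.0 |
| blue | 0.200 | 0 | 96.7 |
| blue | 0.333 | 0 | 93.5 |
| blue | 0.667 | 0 | 93.1 |
| blue | 1.33 | 4.0 | 84.4 |
| blue | 2.50 | 5.8 | 83.4 |

(each reading ± 1 percentage point)

- amount of Q in percent of the L charged, at 12 min, 1.0 h and 4.0 h

I work with the fraction of L left, not with the Q made. I take its logarithm to fall at a rate in proportion to Z (pseudo-first-order in L).

I read the start from the violet run: its L falls to 90.2% by 0.333 h, which gives a rate constant of 0.147 /M/h. So the logarithm in the flask starts to fall at 0.155 /h.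

The violet run also shows the slowing. Between its last two readings the rate is 0.0585 /h, which is 5.29 times slower than its start. If one Z goes per L, the Z taken by L gives a factor of 1.24, less than that. I read the rest as Z wearing away in pairs, so the rate falls as one over one plus time over a wear time. That time is 0.466 h in the violet run and, scaled inversely with the Z charge, 0.932 h in the flask.

I keep 0.144 as the reach: start rate times wear time, the logarithmic loss of L per natural step of one plus time over wear time. It carries the scatter of the readings.

Unslowed, the flask would keep 53.8% of its L at 4.0 h. Slowed, it keeps 78.6%. In the violet run, Q was 0.474 of the L lost at its last reading, so I expect about 10.1% of Q at the end.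

The forecast gives 0.1%, 1.8% and 11%, and it reads the slowing differently: “which points to a reversible step”.

The flask gives 0.206%, 2.88% and 10.3%, so the forecast stands within its margin.

    L + Z → D + J (k = 0.190 /M/h)
    2 Z → G (k = 0.480 /M/h)
    D ⇌ Q (K = 2.90, k = 0.610 /h)
    D ⇌ E (K = 2.60, k = 0.320 /h)

At the start of the flask, L uses Z at 0.28 of the rate at which pairs of Z turn to G, and 11% of the Z charge remains at 4.00 h. The flask then holds 78% of its L, where the reach of 0.144 gave 78.6%. In the green run, with the wear time scaled to its Z charge, the same reach gives 88.4% of L at 2.50 h, and the reading there is 89.4%.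

Readings and results are calculated for an exercise, noise included.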